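Ring C is cut at the aryl ether bond C8a–O1. O1 sits on a ring A carbon (C8a) that is ortho to C4a, the carbon carrying the C4 carbonyl. The enolate oxygen of a 1,3-diketone can therefore be delivered onto an ortho C–Br bond, and ring A needs no phenol there. One copper-catalysed intramolecular O-arylation forms C8a–O1 and closes the pyranone. Its precursor is a 1-(2-bromoaryl)-3-arylpropane-1,3-dione with the oxygens already told apart: benzyl ethers at O5, O6, O3' and O4', a methoxymethyl ether at O7 only. O7 alone is then unmasked and sulfated before a final hydrogenolysis.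

Key step: step 6

Remark: flavone numbering is used (ring A = benzo ring C4a–C8a, ring C = pyranone, ring B = 2-aryl group). The target is taken as the free hydrogen sulfate and is released from its potassium salt in the last operation. All compounds are achiral, so the SMILES carry no stereodescriptors.

Step 1
Reactants: 1 5-bromo-1,2,3-trimethoxybenzene; 2 acetyl chloride
Product: 3 1-(6-bromo-2,3,4-trimethoxyphenyl)ethan-1-one
Conditions: AlCl3 (1.3 equiv), CH2Cl2, 0 °C → rt
Reagents that add atoms: none
Why: Friedel–Crafts acylation at one of the two symmetry-equivalent free positions, each ortho to bromine and activated by an ortho and a para methoxy group; the deactivated ketone should not react twice, and any loss of the methyl group next to the new carbonyl is harmless because step 2 removes all three.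

Step 2
Reactants: 3 1-(6-bromo-2,3,4-trimethoxyphenyl)ethan-1-one
Product: 4 1-(6-bromo-2,3,4-trihydroxyphenyl)ethan-1-one
Conditions: BBr3 (4 equiv), CH2Cl2, −78 °C → rt; then H2O, 0 °C
Reagents that add atoms: none
Why: Lewis-acid cleavage of aryl methyl ethers (BBr3 demethylation), in which each methoxy oxygen is borylated and bromide removes the methyl group by SN2, while the aryl bromide and the ketone are left alone.

Step 3
Reactants: 4 1-(6-bromo-2,3,4-trihydroxyphenyl)ethan-1-one
Product: 5 1-[6-bromo-2,3-dihydroxy-4-(methoxymethoxy)phenyl]ethan-1-one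
Conditions: MOMCl (1.05 equiv), K2CO3 (1.0 equiv), acetone, 0 °C → rt, argon
Reagents that add atoms: chloromethyl methyl ether, COCCl
Why: Regioselective Williamson-type O-alkylation, since O4–H (para to the acetyl group) is the most acidic hydroxyl, whereas O2–H is held in a hydrogen bond to the carbonyl and O3–H is flanked on both sides, so one equivalent of weak base and electrophile should alkylate O4 alone.

Step 4
Reactants: 5 1-[6-bromo-2,3-dihydroxy-4-(methoxymethoxy)phenyl]ethan-1-one
Product: 6 1-[2,3-bis(benzyloxy)-6-bromo-4-(methoxymethoxy)phenyl]ethan-1-one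
Conditions: BnBr (2.5 equiv), K2CO3 (3 equiv), DMF, 60 °C
Reagents that add atoms: benzyl bromide, BrCc1ccccc1
Why: Williamson ether synthesis, in which excess base and benzyl bromide in warm DMF should benzylate both remaining phenols, the chelated O2–H included, while the methoxymethyl ether and the aryl bromide are inert.

Step 5
Reactants: 6 1-[2,3-bis(benzyloxy)-6-bromo-4-(methoxymethoxy)phenyl]ethan-1-one; 7 methyl 3,4-bis(benzyloxy)benzoate
Product: 8 1-[2,3-bis(benzyloxy)-6-bromo-4-(methoxymethoxy)phenyl]-3-[3,4-bis(benzyloxy)phenyl]propane-1,3-dione (keto–enol mixture)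
Conditions: NaH (3 equiv), THF, 0 °C → reflux; then cold 1 M HCl to pH 5
Reagents that add atoms: none
Why: Crossed Claisen condensation, in which the methyl ketone is the only enolisable partner, its sodium enolate is C-acylated by the non-enolisable ester, deprotonation of the diketone drives the equilibrium, and the twisted, doubly ortho-substituted ketone carbonyl resists self-aldol reaction.

Step 6
Reactants: 8 1-[2,3-bis(benzyloxy)-6-bromo-4-(methoxymethoxy)phenyl]-3-[3,4-bis(benzyloxy)phenyl]propane-1,3-dione
Product: 9 5,6-bis(benzyloxy)-2-[3,4-bis(benzyloxy)phenyl]-7-(methoxymethoxy)-4H-chromen-4-one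
Conditions: CuI (10 mol %), N,N-dimethylglycine hydrochloride (20 mol %), K2CO3 (3 equiv), dry degassed DMF, 100 °C, argon
Reagents that add atoms: none
Why: K2CO3 converts the diketone into its chelating enolate, which binds CuI (monovalent copper); oxidative addition of the neighbouring, ortho-acyl-activated C8a–Br bond gives an aryl copper enolate (trivalent copper), and C–O reductive elimination joins the enolate oxygen on the ring B side to C8a. The closest known reaction type is the Ullmann-type intramolecular O-arylation of 1-(2-haloaryl)-1,3-diketones to chromones and flavones, run with CuI and an amino acid ligand or, on activated rings, with base alone. Ring C closes as a six-membered pyranone by 6-exo attack of oxygen at the aromatic carbon C8a, the bromide leaving from outside the new ring. No stereocenter is formed. The step needs O- over C-arylation and the right ring oxygen: attack by C3 or by the oxygen on the ring A side would give a four-membered ring, so only the ring B side oxygen can close, and the single bromine, placed on the symmetric arene in step 1, fixes C8a and with it the 5,6,7-oxygen pattern. Because every phenol is masked as a benzyl or methoxymethyl ether, neither intermolecular diaryl ether formation nor copper-mediated phenol oxidation can compete.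

Step 7
Reactants: 9 5,6-bis(benzyloxy)-2-[3,4-bis(benzyloxy)phenyl]-7-(methoxymethoxy)-4H-chromen-4-one
Product: 10 5,6-bis(benzyloxy)-2-[3,4-bis(benzyloxy)phenyl]-7-hydroxy-4H-chromen-4-one
Conditions: HCl (1.25 M in MeOH), THF, 40 °C
Reagents that add atoms: none
Why: Acid-catalysed acetal cleavage, in which the methoxymethyl ether ionises in methanolic HCl and is trapped as dimethoxymethane while aryl benzyl ethers and the flavone are stable; partial loss of the chelated 5-O-benzyl group would be harmless, since O5–H is not sulfated and is freed later anyway.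

Step 8
Reactants: 10 5,6-bis(benzyloxy)-2-[3,4-bis(benzyloxy)phenyl]-7-hydroxy-4H-chromen-4-one
Product: 11 potassium 5,6-bis(benzyloxy)-2-[3,4-bis(benzyloxy)phenyl]-4-oxo-4H-chromen-7-yl sulfate
Conditions: SO3·pyridine (3 equiv), pyridine, 50 °C; then KOH (1 M in MeOH) to pH 8, 0 °C
Reagents that add atoms: sulfur trioxide–pyridine complex, O=S(=O)([O-])[n+]1ccccc1; potassium hydroxide, [K+].[OH-]
Why: O-sulfonation of a phenol by a sulfur trioxide–amine complex, in which the 7-hydroxyl is the only free OH so the site is fixed by the protecting-group pattern, and exchange of pyridinium for potassium gives a neutral salt free of the amine that would slow the next hydrogenolysis.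

Step 9
Reactants: 11 potassium 5,6-bis(benzyloxy)-2-[3,4-bis(benzyloxy)phenyl]-4-oxo-4H-chromen-7-yl sulfate
Product: 13 5,6-dihydroxy-2-(3,4-dihydroxyphenyl)-4-oxo-4H-chromen-7-yl hydrogen sulfate (6-hydroxyluteolin 7-sulfate), via potassium 6-hydroxyluteolin 7-sulfate 12 (not isolated)
Conditions: H2 (1 atm), Pd/C (10 % Pd), THF–MeOH–H2O, rt, filtration under argon; then 0.1 M HCl (1.0 equiv), 0 °C, C18 desalting, freeze-drying
Reagents that add atoms: none
Why: Catalytic hydrogenolysis of aryl benzyl ethers, which should cleave the four O–CH2Ph bonds under neutral conditions that leave the sulfate monoester salt and the C2–C3 double bond intact; one equivalent of cold dilute acid then converts the potassium salt into the hydrogen sulfate.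

Compound list
1 | 5-bromo-1,2,3-trimethoxybenzene | COc1cc(Br)cc(OC)c1OC | starting material
2 | acetyl chloride | CC(Cl)=O | starting material
3 | 1-(6-bromo-2,3,4-trimethoxyphenyl)ethan-1-one | CC(=O)c1c(Br)cc(OC)c(OC)c1OC | intermediate
4 | 1-(6-bromo-2,3,4-trihydroxyphenyl)ethan-1-one | CC(=O)c1c(Br)cc(O)c(O)c1O | intermediate
5 | 1-[6-bromo-2,3-dihydroxy-4-(methoxymethoxy)phenyl]ethan-1-one | CC(=O)c1c(Br)cc(OCOC)c(O)c1O | intermediate
6 | 1-[2,3-bis(benzyloxy)-6-bromo-4-(methoxymethoxy)phenyl]ethan-1-one | CC(=O)c1c(Br)cc(OCOC)c(OCc2ccccc2)c1OCc1ccccc1 | intermediate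
7 | methyl 3,4-bis(benzyloxy)benzoate | COC(=O)c1ccc(OCc2ccccc2)c(OCc2ccccc2)c1 | starting material
8 | 1-[2,3-bis(benzyloxy)-6-bromo-4-(methoxymethoxy)phenyl]-3-[3,4-bis(benzyloxy)phenyl]propane-1,3-dione | O=C(CC(=O)c1c(Br)cc(OCOC)c(OCc2ccccc2)c1OCc1ccccc1)c1ccc(OCc2ccccc2)c(OCc2ccccc2)c1 | intermediate
9 | 5,6-bis(benzyloxy)-2-[3,4-bis(benzyloxy)phenyl]-7-(methoxymethoxy)-4H-chromen-4-one | O=c1cc(-c2ccc(OCc3ccccc3)c(OCc3ccccc3)c2)oc2cc(OCOC)c(OCc3ccccc3)c(OCc3ccccc3)c12 | intermediate
10 | 5,6-bis(benzyloxy)-2-[3,4-bis(benzyloxy)phenyl]-7-hydroxy-4H-chromen-4-one | O=c1cc(-c2ccc(OCc3ccccc3)c(OCc3ccccc3)c2)oc2cc(O)c(OCc3ccccc3)c(OCc3ccccc3)c12 | intermediate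
11 | potassium 5,6-bis(benzyloxy)-2-[3,4-bis(benzyloxy)phenyl]-4-oxo-4H-chromen-7-yl sulfate | O=c1cc(-c2ccc(OCc3ccccc3)c(OCc3ccccc3)c2)oc2cc(OS(=O)(=O)[O-])c(OCc3ccccc3)c(OCc3ccccc3)c12.[K+] | intermediate
12 | potassium 6-hydroxyluteolin 7-sulfate | O=c1cc(-c2ccc(O)c(O)c2)oc2cc(OS(=O)(=O)[O-])c(O)c(O)c12.[K+] | intermediate
13 | 6-hydroxyluteolin 7-sulfate | O=c1cc(-c2ccc(O)c(O)c2)oc2cc(OS(=O)(=O)O)c(O)c(O)c12 | target

Total step count: 9
Longest linear sequence: 9 steps (1 → 13); ester 7 is bought and enters at step 5.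

Steps most likely to fail

1. Step 6. Oxidative addition of copper into the electron-rich, doubly ortho-substituted C8a–Br bond may be slow, so that retro-Claisen cleavage of the diketone by hot carbonate and protodebromination outrun ring closure. The fallback sets out from 6 and comes back at 10; it installs O1 on ring A first and closes ring C at C2–O1 instead. Hydroxylation of the bromide under zerovalent palladium catalysis (Pd2(dba)3, t-BuXPhos, KOH, dioxane–H2O, 90 °C) would give 1-[2,3-bis(benzyloxy)-6-hydroxy-4-(methoxymethoxy)phenyl]ethan-1-one F1. Claisen condensation of its dianion with ester 7 (LiHMDS, 4 equiv, THF, −78 °C → rt) would give 1-[2,3-bis(benzyloxy)-6-hydroxy-4-(methoxymethoxy)phenyl]-3-[3,4-bis(benzyloxy)phenyl]propane-1,3-dione F2. Acid-catalysed cyclodehydration (HCl in MeOH–THF, 50 °C), in which the phenol oxygen adds to the ring B side carbonyl and the methoxymethyl ether is lost in the same pot, would then give 10.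

2. Step 3. Site selectivity may be lost (alkylation at O3 or double alkylation), and the pyrogallol-type triol may be oxidised under base. The fallback sets out from 4 and comes back at 6; it replaces the one-shot mono-protection by a stepwise sequence that uses the chelated O2–H as the fixed point. Two equivalents of MOMCl (K2CO3, acetone, rt) should leave only the hydrogen-bonded hydroxyl, giving 1-[6-bromo-2-hydroxy-3,4-bis(methoxymethoxy)phenyl]ethan-1-one F3. Benzylation (BnBr, K2CO3, DMF, 60 °C) gives 1-[2-(benzyloxy)-6-bromo-3,4-bis(methoxymethoxy)phenyl]ethan-1-one F4, and methanolic HCl frees the catechol 1-[2-(benzyloxy)-6-bromo-3,4-dihydroxyphenyl]ethan-1-one F5. Of its two hydroxyls only O4–H is para to the acyl group, so one equivalent of MOMCl and K2CO3 should give 1-[2-(benzyloxy)-6-bromo-3-hydroxy-4-(methoxymethoxy)phenyl]ethan-1-one F6, and benzylation of O3–H then gives 6.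

3. Step 9. The four-fold hydrogenolysis of an ionic, poorly soluble substrate may be slow or incomplete, with saturation of the C2–C3 double bond on prolonged exposure. The fallback sets out from 9 and comes back at 12; it removes the benzyl ethers before sulfation and carries the phenols as acetates. Hydrogenolysis of neutral 9 (H2, Pd/C, THF–MeOH) would give 5,6-dihydroxy-2-(3,4-dihydroxyphenyl)-7-(methoxymethoxy)-4H-chromen-4-one F7. Acetylation (Ac2O, pyridine) gives 2-[3,4-bis(acetyloxy)phenyl]-7-(methoxymethoxy)-4-oxo-4H-chromene-5,6-diyl diacetate F8. Trifluoroacetic acid in wet CH2Cl2 (0 °C → rt) removes the methoxymethyl group without touching aryl acetates, giving 2-[3,4-bis(acetyloxy)phenyl]-7-hydroxy-4-oxo-4H-chromene-5,6-diyl diacetate F9. Sulfation with SO3·pyridine gives pyridinium 5,6-bis(acetyloxy)-2-[3,4-bis(acetyloxy)phenyl]-4-oxo-4H-chromen-7-yl sulfate F10. K2CO3 in MeOH under argon then removes the four acetates and exchanges the cation, giving 12, which is acidified as in step 9.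

Further compounds
F1 | step 6 | 1-[2,3-bis(benzyloxy)-6-hydroxy-4-(methoxymethoxy)phenyl]ethan-1-one | CC(=O)c1c(O)cc(OCOC)c(OCc2ccccc2)c1OCc1ccccc1
F2 | step 6 | 1-[2,3-bis(benzyloxy)-6-hydroxy-4-(methoxymethoxy)phenyl]-3-[3,4-bis(benzyloxy)phenyl]propane-1,3-dione | O=C(CC(=O)c1c(O)cc(OCOC)c(OCc2ccccc2)c1OCc1ccccc1)c1ccc(OCc2ccccc2)c(OCc2ccccc2)c1
F3 | step 3 | 1-[6-bromo-2-hydroxy-3,4-bis(methoxymethoxy)phenyl]ethan-1-one | CC(=O)c1c(Br)cc(OCOC)c(OCOC)c1O
F4 | step 3 | 1-[2-(benzyloxy)-6-bromo-3,4-bis(methoxymethoxy)phenyl]ethan-1-one | CC(=O)c1c(Br)cc(OCOC)c(OCOC)c1OCc1ccccc1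
F5 | step 3 | 1-[2-(benzyloxy)-6-bromo-3,4-dihydroxyphenyl]ethan-1-one | CC(=O)c1c(Br)cc(O)c(O)c1OCc1ccccc1
F6 | step 3 | 1-[2-(benzyloxy)-6-bromo-3-hydroxy-4-(methoxymethoxy)phenyl]ethan-1-one | CC(=O)c1c(Br)cc(OCOC)c(O)c1OCc1ccccc1
F7 | step 9 | 5,6-dihydroxy-2-(3,4-dihydroxyphenyl)-7-(methoxymethoxy)-4H-chromen-4-one | O=c1cc(-c2ccc(O)c(O)c2)oc2cc(OCOC)c(O)c(O)c12
F8 | step 9 | 2-[3,4-bis(acetyloxy)phenyl]-7-(methoxymethoxy)-4-oxo-4H-chromene-5,6-diyl diacetate | CC(=O)Oc1ccc(-c2cc(=O)c3c(OC(C)=O)c(OC(C)=O)c(OCOC)cc3o2)cc1OC(C)=O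
F9 | step 9 | 2-[3,4-bis(acetyloxy)phenyl]-7-hydroxy-4-oxo-4H-chromene-5,6-diyl diacetate | CC(=O)Oc1ccc(-c2cc(=O)c3c(OC(C)=O)c(OC(C)=O)c(O)cc3o2)cc1OC(C)=O
F10 | step 9 | pyridinium 5,6-bis(acetyloxy)-2-[3,4-bis(acetyloxy)phenyl]-4-oxo-4H-chromen-7-yl sulfate | CC(=O)Oc1ccc(-c2cc(=O)c3c(OC(C)=O)c(OC(C)=O)c(OS(=O)(=O)[O-])cc3o2)cc1OC(C)=O.c1cc[nH+]cc1
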